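## Analysis of the target

- The target is an acyclic C50 carotenoid. In carotenoid numbering the chain runs C1–C15/C15'–C1'. C2 bears a prenyl branch (C1''H2–C2''H=C3''(CH3)2), C2' bears a 3-hydroxy-3-methylbutyl branch, and C1, C1' and the end of the C2' branch are tertiary carbinols.
- The only ring is the trans-oxirane O/C3/C4. Its carbon C4 is bonded directly to C5 of an all-E dodecaene that runs without a break from C5=C6 to C3'=C4'.
- There are four stereocentres: the contiguous triad C2 (R), C3 (R), C4 (R) on the left and the lone C2' (S) on the right. With 24 sp2 carbons between them, neither end can control the other.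
- The C4–O bond is the sensitive point. Acid ionises it to a polyenyl cation, the free C1–OH is placed to capture C4 in a five-membered ring, zerovalent palladium can ionise it as a vinyl oxirane, and a carbanion at C7 or at any vinylogous position expels the oxygen.
- Of the thirteen C=C bonds the most nucleophilic is the isolated, trisubstituted C2''=C3'' bond and not C3=C4. Every oxidative route to the oxirane therefore has a chemoselectivity problem, and the polyene itself does not tolerate oxidants.
- C1–C3 with the branch on C2 is, carbon for carbon, a lavandulyl C10 skeleton, and so is C1'–C3' with its branch. The priority order is the same at both centres, so the descriptors 2R and 2'S show that the two units have opposite spatial sense.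
- The ends therefore differ in constitution, oxidation level and handedness. This rules out a two-directional synthesis, although the core C8–C8' is symmetric.
- The plan uses one feature: the oxirane bond C3–C4 and the alkene C3'=C4' are the same locus of the two lavandulyl units. Each is a former carbonyl carbon joined to an allylic carbon, once with the oxygen kept and once with the oxygen lost.

## Retrosynthetic reasoning

**C7=C8.** The last cut divides 33 into the C15 epoxy enal 18 and the C35 phosphonium salt 31 (Wittig olefination). The oxirane dictates the polarity. A carbanion at C7 would be conjugated through C5=C6 to the C4–O bond and would open the ring. In 18 the formyl group instead withdraws electron density from C4 and makes the oxirane as robust as it can be. The cut lies here and not at C11=C12 or C15=C15' because C8–C8' is then exactly the commercial dialdehyde 27. The forward reaction runs in basic medium, and it is the only step that the complete polyenyl oxirane has to see.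

**C3–C4 together with C4–O (key disconnection).**
- From 18 through 17 to 16 only protecting groups and the oxidation level at C7 change.
- In 16 the C3–C4 bond and the C4–O bond are cut in one stroke. This gives aldehyde 7 (C1–C3 with both branches, C2 already set) and the allylic sulfonium salt 13 (C4–C7 with the C5 methyl group and the E-C5=C6 bond).
- The cut turns the oxirane from an oxidation problem into a C–C bond formation. No oxidant meets the prenyl alkene, and the ring oxygen is simply the carbonyl oxygen of 7.
- The forward reaction is a sulfonium ylide epoxidation through 14 and 15. It has to join the fragments, close the ring and set C3 and C4 in the right sense relative to C2.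
- Sulfide 12 controls C4, the trans preference ties C3 to C4, and the intrinsic facial bias of 7 points the same way.
- The product holds the whole stereotriad, while neither precursor holds more than one carbon stereocentre of the target.

**S–C4.** 13 is cut into sulfide 12, which is bought and recovered after the key step, and bromide 11. 11 goes back through 10 and 9 to 8. The allylic oxidation of 9 is chosen because it gives the E isomer only. The geometry of C5=C6 is thus fixed before the key step and never depends on an olefination.

**C7'=C8'.** 31 is traced through 30 to aldehyde 29, and 29 is cut into the C15 phosphonium salt 26 and the symmetric C20 dialdehyde 27. 27 brings seven double bonds and four methyl groups in one purchase. The forward reaction must stop after one of the two formyl groups has reacted, which an excess of 27 should secure.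

**C3'=C4'.** 26 comes from 25 and 24, and 24 is cut into aldehyde 21 and phosphonate 22. This is the same locus as in the key step, with the same C5 pattern X–CH2–C(CH3)=CH–. Here phosphorus instead of sulfur carries the oxygen away and leaves the E-alkene.

**Both aldehydes from one racemate.** 7 and 21 each hold all ten carbons of 1. 7 has the spatial sense of 2 and 21 that of 3, so one kinetic resolution of racemic 1 feeds both ends and neither enantiomer is discarded. The difference in hydration level comes from hydrating one alkene of 2 (to 4) and both alkenes of 3 (to 19).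

## Alternatives that were turned down

**Alternative 1:** the textbook C20 + C10 + C20 plan.
- Disconnection: C11=C12 and C11'=C12'.
- Forward key step: two Wittig reactions of the central dialdehyde A3 with the right-hand salt A4 and the oxirane-bearing salt A2. The oxirane would be made earlier by epoxidation of C3=C4 in dienoate A1.
- Why turned down:
  - In A1 the isolated trisubstituted prenyl alkene is more nucleophilic than the disubstituted, ester-conjugated C3=C4, so electrophilic oxidants attack the wrong bond.
  - Hydroxyl direction from C1–OH reaches both alkenes (homoallylic and bishomoallylic).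
  - A2 can only be made from an allylic alcohol under acidic or halide conditions next to a vinyl oxirane.
  - The ylide of A2 is a vinylogous β-oxido carbanion that should open the ring.
  - Each side needs two C5 homologations, which costs more steps than the route below.

**Alternative 2:** oxygen last.
- Disconnection: both C–O bonds of the oxirane in the finished tridecaene A5.
- Forward key step: a hydroxyl-directed, catalyst-controlled epoxidation that would tell the two enantiomorphic homoallylic alcohol ends apart.
- Why turned down:
  - A5 offers two homoallylic alcohol/alkene pairs plus the bishomoallylic prenyl alkene.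
  - Peroxide/metal systems oxidise a conjugated polyene.
  - The Lewis acidic catalyst would ionise the product faster than it forms.
  - A5 needs the same fragments as the target, so nothing is simplified.

**Alternative 3:** the same C3–C4/C4–O cut, but as the very last step.
- Forward key step: ylide epoxidation of 7 with the C40 polyenyl sulfonium salt A6.
- What it would gain: the oxirane would be spared all later steps.
- Why turned down:
  - A dialkyl sulfide is a good nucleofuge and the dodecaenylmethyl cation is highly stabilised, so A6 should dissociate instead of persisting.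
  - Its ylide spreads the charge over the whole chain, so it should be a poor nucleophile that adds reversibly.
  - Reversible addition removes the kinetic basis of the stereocontrol.

Key step: step 10

Assumption: (1R,4R,5R)-12 is taken to be the enantiomer of the sulfide whose allylic ylides give (R,R)-oxiranes, as the steric model in step 10 predicts. If the sense is the opposite, its mirror image from (S)-limonene is used and nothing else changes.

## Steps

**Step 1**
Reactants: 1 (±)-lavandulol
Product: 2 (S)-lavandulyl acetate and 3 (R)-lavandulol (slow-reacting enantiomer, recovered)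
Conditions: porcine pancreatic lipase, vinyl acetate, hexane, rt, run past half conversion (about 55–60 %), chromatography
Reagents that add atoms: vinyl acetate, C=COC(C)=O
Why: Lipase-catalysed kinetic resolution by irreversible transesterification, in which the (S)-alcohol is expected to be acylated faster. Running past half conversion should leave 3 enantiopure, which matters because C2' is never corrected later, while a lower enantiopurity of 2 is repaired in step 10. Both enantiomers are used.

**Step 2**
Reactants: 2 (S)-lavandulyl acetate
Product: 4 (2R)-2-(2-hydroxypropan-2-yl)-5-methylhex-4-en-1-yl acetate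
Conditions: Co(acac)2 (cat.), PhSiH3 (limiting, slow addition), O2 (1 atm), THF, 0 °C
Reagents that add atoms: dioxygen, O=O
Why: Mukaiyama hydration: hydrogen atom transfer from a cobalt hydride goes fastest to the unhindered terminal CH2 of the 1,1-disubstituted alkene, the tertiary C1 radical is trapped by O2, and the trisubstituted prenyl alkene reacts more slowly, so limiting the silane should stop the reaction at 4. The C1 radical has only 4-exo or 5-endo paths to the prenyl alkene and should not cyclise. C2 is untouched, and the acetate from step 1 protects the primary alcohol.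

**Step 3**
Reactants: 4 (2R)-2-(2-hydroxypropan-2-yl)-5-methylhex-4-en-1-yl acetate
Product: 5 (2R)-5-methyl-2-[2-(triethylsilyloxy)propan-2-yl]hex-4-en-1-yl acetate
Conditions: TESOTf, 2,6-lutidine, CH2Cl2, 0 °C
Reagents that add atoms: triethylsilyl trifluoromethanesulfonate, CC[Si](CC)(CC)OS(=O)(=O)C(F)(F)F
Why: A hindered tertiary alcohol needs the silyl triflate. The TES ether blocks retro-aldol cleavage and hydrogen bonding at the aldehyde stage and makes C(CH3)2OTES the large group for step 10.

**Step 4**
Reactants: 5 (2R)-5-methyl-2-[2-(triethylsilyloxy)propan-2-yl]hex-4-en-1-yl acetate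
Product: 6 (2R)-5-methyl-2-[2-(triethylsilyloxy)propan-2-yl]hex-4-en-1-ol
Conditions: K2CO3 (cat.), MeOH, rt
Reagents that add atoms: none
Why: Base-catalysed transesterification removes the primary acetate, and a tertiary TES ether is stable to carbonate in methanol.

**Step 5**
Reactants: 6 (2R)-5-methyl-2-[2-(triethylsilyloxy)propan-2-yl]hex-4-en-1-ol
Product: 7 (2S)-5-methyl-2-[2-(triethylsilyloxy)propan-2-yl]hex-4-enal
Conditions: Dess–Martin periodinane, NaHCO3, CH2Cl2, 0 °C to rt
Reagents that add atoms: none
Why: Dess–Martin oxidation under buffered, non-basic conditions should give the α-branched aldehyde without epimerisation at C2 and without touching the alkene. The descriptor changes only because CHO outranks the carbinol carbon. 7 is used at once.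

**Step 6**
Reactants: 8 prenol (3-methylbut-2-en-1-ol)
Product: 9 tert-butyldimethyl(3-methylbut-2-enyloxy)silane
Conditions: TBSCl, imidazole, CH2Cl2, rt
Reagents that add atoms: tert-butyldimethylsilyl chloride, CC(C)(C)[Si](C)(C)Cl
Why: Standard silylation. A silyl ether is chosen for C7–O because it is a poor leaving group next to the later ylide and falls together with the TES group in step 11.

**Step 7**
Reactants: 9 tert-butyldimethyl(3-methylbut-2-enyloxy)silane
Product: 10 (2E)-4-(tert-butyldimethylsilyloxy)-2-methylbut-2-en-1-ol
Conditions: SeO2 (cat.), t-BuOOH, CH2Cl2, 0 °C to rt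
Reagents that add atoms: selenium dioxide (oxygen carrier), O=[Se]=O; tert-butyl hydroperoxide (terminal oxidant), CC(C)(C)OO
Why: Selenium dioxide allylic oxidation (ene reaction, then [2,3]-shift) oxidises the (E)-methyl group of a trisubstituted alkene. This fixes the E geometry of the later C5=C6 bond.

**Step 8**
Reactants: 10 (2E)-4-(tert-butyldimethylsilyloxy)-2-methylbut-2-en-1-ol
Product: 11 [(2E)-4-bromo-3-methylbut-2-enyloxy](tert-butyl)dimethylsilane
Conditions: CBr4, PPh3, CH2Cl2, 0 °C
Reagents that add atoms: carbon tetrabromide, BrC(Br)(Br)Br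
Why: Appel reaction: neutral SN2 bromination of a primary allylic alcohol, with no allylic shift expected and the silyl ether left intact.

**Step 9**
Reactants: 11 [(2E)-4-bromo-3-methylbut-2-enyloxy](tert-butyl)dimethylsilane; 12 (1R,4R,5R)-isothiocineole (4,7,7-trimethyl-6-thiabicyclo[3.2.1]octane)
Product: 13 S-[(2E)-4-(tert-butyldimethylsilyloxy)-2-methylbut-2-enyl]-(1R,4R,5R)-isothiocineolium triflate (exo at sulfur)
Conditions: LiOTf, CH2Cl2/H2O, rt
Reagents that add atoms: lithium trifluoromethanesulfonate, [Li+].[O-]S(=O)(=O)C(F)(F)F
Why: S-Alkylation of the sulfide by the allylic bromide with anion exchange in a two-phase system. The sulfide should be alkylated on its exo lone pair (syn to the one-carbon bridge), so a single configuration at sulfur is expected.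

**Step 10**
Reactants: 13 allylic isothiocineolium triflate; 7 (2S)-5-methyl-2-[2-(triethylsilyloxy)propan-2-yl]hex-4-enal
Product: 16 tert-butyl{(2E)-3-[(2R,3R)-3-{(3R)-2,6-dimethyl-2-(triethylsilyloxy)hept-5-en-3-yl}oxiran-2-yl]but-2-enyloxy}dimethylsilane (C1–C7 unit; 2R,3R,4R; 5E), via sulfonium ylide 14 (not isolated), via anti-betaine 15 (not isolated)
Conditions: P2-Et phosphazene base added to 13 + 7, CH2Cl2, −78 °C to −40 °C
Reagents that add atoms: none
Why: This is an asymmetric sulfonium ylide epoxidation (Corey–Chaykovsky type), a reaction type established for allylic and benzylic salts of this sulfide with aromatic, unsaturated and aliphatic aldehydes. The base removes the most acidic proton, C4–H next to S+, to give ylide 14 in the presence of 7, whose hindered tertiary C2–H is removed far more slowly, so C2 should not epimerise. C4 of 14 adds to the carbonyl carbon C3 to give anti-betaine 15, which after rotation about C3–C4 closes the oxirane by a 3-exo-tet SN2 displacement of sulfide 12 with inversion at C4. C4 is controlled by the sulfide: the alkenyl residue of the exo S-substituent lies on the side of the sulfur lone pair (reinforced by the C5 methyl group) and the gem-dimethyl carbon of the bicycle shields one face of the ylide carbon, so bonding on the open face should lead to 4R after inversion. C3 follows from the preference for the anti-betaine, since the syn-betaine of a bulky α-branched aldehyde forms reversibly and closes slowly, which gives the trans-oxirane and hence 3R; the same aldehyde face is the Felkin–Anh face of 7 with C(CH3)2OTES as the large group, so reagent and substrate are matched. α-Attack is secured because only the α-adduct has a leaving group placed for irreversible ring closure, and a [2,3]-shift is excluded because the sulfide has no other α-hydrogen than a bridgehead one. Chemoselectivity is inherent, since no oxidant is present and C2''=C3'' and C5=C6 are untouched. Residual minor enantiomer of 7 is turned into a diastereomeric oxirane and is removed by chromatography at this stage.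

**Step 11**
Reactants: 16 bis-silylated C1–C7 oxirane
Product: 17 (2E)-3-[(2R,3R)-3-{(3R)-2-hydroxy-2,6-dimethylhept-5-en-3-yl}oxiran-2-yl]but-2-en-1-ol
Conditions: TBAF, THF, 0 °C to rt
Reagents that add atoms: none
Why: Fluoride cleaves the primary TBS and the tertiary TES ether in one operation. The medium is never acidic, so the vinyl oxirane should survive, and 4-exo or 5-endo attack of the C1 oxygen is slow under these conditions.

**Step 12**
Reactants: 17 epoxy diol
Product: 18 (2E)-3-[(2R,3R)-3-{(3R)-2-hydroxy-2,6-dimethylhept-5-en-3-yl}oxiran-2-yl]but-2-enal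
Conditions: MnO2 (activated, excess), CH2Cl2, rt
Reagents that add atoms: none
Why: MnO2 oxidises only the primary allylic alcohol under neutral conditions. The formyl group then deactivates C4 towards ionisation.

**Step 13**
Reactants: 3 (R)-lavandulol
Product: 19 (3S)-3-(hydroxymethyl)-2,6-dimethylheptane-2,6-diol
Conditions: Co(acac)2 (cat.), PhSiH3 (excess), O2 (1 atm), THF, rt
Reagents that add atoms: dioxygen, O=O
Why: Exhaustive Mukaiyama hydration gives Markovnikov alcohols at both alkenes through tertiary radicals. No selectivity is needed here, and C2' is untouched (the descriptor changes by priority only).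

**Step 14**
Reactants: 19 (3S)-3-(hydroxymethyl)-2,6-dimethylheptane-2,6-diol
Product: 20 tris(triethylsilyl) ether of 19
Conditions: TESOTf, 2,6-lutidine, CH2Cl2, 0 °C to rt
Reagents that add atoms: triethylsilyl trifluoromethanesulfonate, CC[Si](CC)(CC)OS(=O)(=O)C(F)(F)F
Why: Exhaustive silylation with the silyl triflate. It prevents lactol formation and retro-aldol cleavage at the aldehyde stage.

**Step 15**
Reactants: 20 tris(triethylsilyl) ether of 19
Product: 21 (2R)-5-methyl-5-(triethylsilyloxy)-2-[2-(triethylsilyloxy)propan-2-yl]hexanal
Conditions: (COCl)2, DMSO, CH2Cl2, −78 to −40 °C; Et3N, −78 °C to rt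
Reagents that add atoms: none
Why: Swern conditions convert a primary TES ether directly into the aldehyde, because activated DMSO attacks the least hindered silyl ether oxygen while the two tertiary TES ethers stay. This known shortcut saves a separate deprotection.

**Step 16**
Reactants: 21 (2R)-aldehyde; 22 triethyl 3-methyl-4-phosphonocrotonate
Product: 24 ethyl (2E,4E,6S)-3,9-dimethyl-9-(triethylsilyloxy)-6-[2-(triethylsilyloxy)propan-2-yl]deca-2,4-dienoate, via lithiated phosphonate 23 (not isolated)
Conditions: LiHMDS, THF/DMPU, −78 to 0 °C
Reagents that add atoms: none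
Why: Horner–Wadsworth–Emmons olefination forms C3'=C4' with the E selectivity typical of stabilised phosphonates. The delocalised anion 23 equilibrates, so the E geometry at C5'=C6' should predominate and the minor isomer is removed by chromatography. The weakly basic anion should not epimerise C2'.

**Step 17**
Reactants: 24 dienoate
Product: 25 (2E,4E,6S)-3,9-dimethyl-9-(triethylsilyloxy)-6-[2-(triethylsilyloxy)propan-2-yl]deca-2,4-dien-1-ol
Conditions: i-Bu2AlH, CH2Cl2, −78 °C
Reagents that add atoms: none
Why: 1,2-Reduction of a conjugated ester to the allylic alcohol, with silyl ethers and diene left inert.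

**Step 18**
Reactants: 25 dienol
Product: 26 [(2E,4E,6S)-9-hydroxy-6-(2-hydroxypropan-2-yl)-3,9-dimethyldeca-2,4-dienyl]triphenylphosphonium bromide
Conditions: PPh3·HBr (slight excess), MeOH, rt
Reagents that add atoms: triphenylphosphine hydrobromide, [Br-].c1ccc(cc1)[PH+](c1ccccc1)c1ccccc1
Why: Standard carotenoid phosphonium salt formation through the pentadienyl cation, which PPh3 captures irreversibly at the primary terminus C7'. Capture by a hydroxyl group is reversible under these conditions. The acidic methanol also removes both TES groups, which are no longer needed.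

**Step 19**
Reactants: 26 C15 phosphonium bromide; 27 crocetindial (8,8'-diapocarotene-8,8'-dial)
Product: 29 all-E C35 aldehyde (C8 to C1' of the target, C8 = CHO, 2'S), via dienyl ylide 28 (not isolated)
Conditions: NaOMe, CH2Cl2/MeOH, 0 °C to rt, 26 added slowly to 27 (about 2.5 equiv), dark; then EtOH, reflux
Reagents that add atoms: none
Why: Wittig olefination forms C7'=C8'. Excess dialdehyde and slow addition favour reaction at one formyl group only, and unreacted 27 is recovered. The hindered Z isomer at the new bond equilibrates thermally to E, and free tertiary alcohols are tolerated.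

**Step 20**
Reactants: 29 C35 aldehyde
Product: 30 all-E C35 allylic alcohol (C8 = CH2OH)
Conditions: NaBH4, THF/EtOH, 0 °C
Reagents that add atoms: none
Why: 1,2-Reduction of a polyenal by borohydride.

**Step 21**
Reactants: 30 C35 allylic alcohol
Product: 31 all-E C35 triphenylphosphonium bromide (P on C8)
Conditions: PPh3·HBr, CH2Cl2/MeOH, 0 °C to rt, dark
Reagents that add atoms: triphenylphosphine hydrobromide, [Br-].c1ccc(cc1)[PH+](c1ccccc1)c1ccccc1
Why: Same salt formation as in step 18. The primary phosphonium salt with the fully conjugated decaene is the thermodynamic sink of the delocalised cation.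

**Step 22**
Reactants: 31 C35 phosphonium bromide; 18 epoxy enal
Product: 33 target, via polyenyl ylide 32 (not isolated)
Conditions: NaOMe, CH2Cl2/MeOH, −10 °C to rt, argon, dark; then toluene (trace Et3N), 80 °C
Reagents that add atoms: none
Why: Wittig olefination forms C7=C8 with the oxirane on the carbonyl partner, so no carbanion is ever conjugated to C4–O, and the medium stays basic or neutral. The hindered 7Z isomer should equilibrate to all-E on gentle heating in a base-washed aprotic solvent. No protecting group is left to remove.

## Compound list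

1 | (±)-lavandulol | CC(C)=CCC(CO)C(C)=C | starting material
2 | (S)-lavandulyl acetate | CC(C)=CC[C@H](COC(C)=O)C(C)=C | intermediate
3 | (R)-lavandulol | CC(C)=CC[C@@H](CO)C(C)=C | intermediate
4 | (2R)-2-(2-hydroxypropan-2-yl)-5-methylhex-4-en-1-yl acetate | CC(C)=CC[C@H](COC(C)=O)C(C)(C)O | intermediate
5 | (2R)-5-methyl-2-[2-(triethylsilyloxy)propan-2-yl]hex-4-en-1-yl acetate | CC(C)=CC[C@H](COC(C)=O)C(C)(C)O[Si](CC)(CC)CC | intermediate
6 | (2R)-5-methyl-2-[2-(triethylsilyloxy)propan-2-yl]hex-4-en-1-ol | CC(C)=CC[C@H](CO)C(C)(C)O[Si](CC)(CC)CC | intermediate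
7 | (2S)-5-methyl-2-[2-(triethylsilyloxy)propan-2-yl]hex-4-enal | CC(C)=CC[C@H](C=O)C(C)(C)O[Si](CC)(CC)CC | intermediate
8 | prenol | CC(C)=CCO | starting material
9 | tert-butyldimethyl(3-methylbut-2-enyloxy)silane | CC(C)=CCO[Si](C)(C)C(C)(C)C | intermediate
10 | (2E)-4-(tert-butyldimethylsilyloxy)-2-methylbut-2-en-1-ol | OC/C(C)=C/CO[Si](C)(C)C(C)(C)C | intermediate
11 | [(2E)-4-bromo-3-methylbut-2-enyloxy](tert-butyl)dimethylsilane | BrC/C(C)=C/CO[Si](C)(C)C(C)(C)C | intermediate
12 | (1R,4R,5R)-isothiocineole (commercial; also one step from (R)-limonene and sulfur) | C[C@@H]1CC[C@@H]2C[C@H]1SC2(C)C | starting material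
13 | allylic isothiocineolium triflate (exo at sulfur) | C[C@@H]1CC[C@@H]2C[C@H]1[S@@+](C/C(C)=C/CO[Si](C)(C)C(C)(C)C)C2(C)C.[O-]S(=O)(=O)C(F)(F)F | intermediate
14 | sulfonium ylide from 13 | C[C@@H]1CC[C@@H]2C[C@H]1[S@@+]([CH-]/C(C)=C/CO[Si](C)(C)C(C)(C)C)C2(C)C | intermediate
15 | anti-betaine (2R,3R,4S) | C[C@@H]1CC[C@@H]2C[C@H]1[S@@+]([C@@H](/C(C)=C/CO[Si](C)(C)C(C)(C)C)[C@H]([O-])[C@@H](CC=C(C)C)C(C)(C)O[Si](CC)(CC)CC)C2(C)C | intermediate
16 | bis-silylated C1–C7 trans-oxirane (2R,3R,4R,5E) | CC(C)=CC[C@H]([C@H]1O[C@@H]1/C(C)=C/CO[Si](C)(C)C(C)(C)C)C(C)(C)O[Si](CC)(CC)CC | intermediate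
17 | epoxy diol (2R,3R,4R,5E) | CC(C)=CC[C@H]([C@H]1O[C@@H]1/C(C)=C/CO)C(C)(C)O | intermediate
18 | epoxy enal (2R,3R,4R,5E) | CC(C)=CC[C@H]([C@H]1O[C@@H]1/C(C)=C/C=O)C(C)(C)O | intermediate
19 | (3S)-3-(hydroxymethyl)-2,6-dimethylheptane-2,6-diol | CC(C)(O)CC[C@@H](CO)C(C)(C)O | intermediate
20 | tris(triethylsilyl) ether of 19 | CC(C)(O[Si](CC)(CC)CC)CC[C@@H](CO[Si](CC)(CC)CC)C(C)(C)O[Si](CC)(CC)CC | intermediate
21 | (2R)-5-methyl-5-(triethylsilyloxy)-2-[2-(triethylsilyloxy)propan-2-yl]hexanal | CC(C)(O[Si](CC)(CC)CC)CC[C@@H](C=O)C(C)(C)O[Si](CC)(CC)CC | intermediate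
22 | triethyl 3-methyl-4-phosphonocrotonate (drawn as E; sold as an E/Z mixture) | CCOC(=O)/C=C(\C)CP(=O)(OCC)OCC | starting material
23 | lithiated phosphonate | CCOC(=O)/C=C(\C)[CH-]P(=O)(OCC)OCC.[Li+] | intermediate
24 | ethyl (2E,4E,6S)-dienoate, bis-TES | CCOC(=O)/C=C(C)/C=C/[C@H](CCC(C)(C)O[Si](CC)(CC)CC)C(C)(C)O[Si](CC)(CC)CC | intermediate
25 | (2E,4E,6S)-dienol, bis-TES | OC/C=C(C)/C=C/[C@H](CCC(C)(C)O[Si](CC)(CC)CC)C(C)(C)O[Si](CC)(CC)CC | intermediate
26 | C15 phosphonium bromide | c1ccccc1[P+](c1ccccc1)(c1ccccc1)C/C=C(C)/C=C/[C@H](CCC(C)(C)O)C(C)(C)O.[Br-] | intermediate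
27 | crocetindial | O=C/C(C)=C/C=C/C(C)=C/C=C/C=C(C)/C=C/C=C(C)/C=O | starting material
28 | dienyl ylide from 26 | c1ccccc1[P+](c1ccccc1)(c1ccccc1)[CH-]/C=C(C)/C=C/[C@H](CCC(C)(C)O)C(C)(C)O | intermediate
29 | all-E C35 aldehyde | O=C/C(C)=C/C=C/C(C)=C/C=C/C=C(C)/C=C/C=C(C)/C=C/C=C(C)/C=C/[C@H](CCC(C)(C)O)C(C)(C)O | intermediate
30 | all-E C35 alcohol | OC/C(C)=C/C=C/C(C)=C/C=C/C=C(C)/C=C/C=C(C)/C=C/C=C(C)/C=C/[C@H](CCC(C)(C)O)C(C)(C)O | intermediate
31 | all-E C35 phosphonium bromide | c1ccccc1[P+](c1ccccc1)(c1ccccc1)C/C(C)=C/C=C/C(C)=C/C=C/C=C(C)/C=C/C=C(C)/C=C/C=C(C)/C=C/[C@H](CCC(C)(C)O)C(C)(C)O.[Br-] | intermediate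
32 | polyenyl ylide from 31 | c1ccccc1[P+](c1ccccc1)(c1ccccc1)[CH-]/C(C)=C/C=C/C(C)=C/C=C/C=C(C)/C=C/C=C(C)/C=C/C=C(C)/C=C/[C@H](CCC(C)(C)O)C(C)(C)O | intermediate
33 | (2R,3R,4R,2'S)-3,4-epoxy-2'-(3-hydroxy-3-methylbutyl)-2-(3-methylbut-2-enyl)-3',4'-didehydro-1,2,1',2'-tetrahydro-ψ,ψ-carotene-1,1'-diol | CC(C)=CC[C@H]([C@H]1O[C@@H]1/C(C)=C/C=C/C(C)=C/C=C/C(C)=C/C=C/C=C(C)/C=C/C=C(C)/C=C/C=C(C)/C=C/[C@H](CCC(C)(C)O)C(C)(C)O)C(C)(C)O | target

## Step count and least certain steps

Total step count: 22. Longest linear sequence: 11 steps (step 1, steps 13–21, step 22).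

**Step 10 (key step).**
- What may go wrong:
  - Addition to the hindered, neopentyl-like aldehyde may be slow. The ylide could then decay by 1,4-loss of silanolate or by proton transfer from C2–H, which would epimerise C2.
  - Insufficient reversibility of syn-betaine formation would lower the trans selectivity.
- Fallback: it sets out from 7 and comes back at 17. The oxirane oxygen is introduced by nucleophilic instead of electrophilic oxidation.
  - Wittig reaction of 7 with 1-(triphenylphosphoranylidene)propan-2-one gives the (E)-enone F1.
  - Weitz–Scheffer type epoxidation with tert-butyl hydroperoxide follows, under a La(O-i-Pr)3/BINOL/Ph3As=O catalyst with the BINOL enantiomer matched to the 3R,4R sense. It attacks only the electron-poor C3=C4 bond, leaves the electron-rich prenyl alkene alone, and gives the trans-epoxy ketone F2.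
  - Horner–Wadsworth–Emmons reaction with triethyl phosphonoacetate and NaH builds C5=C6 and gives, after separation of the geometric isomers, the epoxy enoate F3.
  - i-Bu2AlH gives the allylic alcohol F4, and TBAF gives 17.

**Step 22.**
- What may go wrong:
  - Methoxide or the ylide may deprotonate the C5 methyl group of the γ,δ-epoxy enal, with eliminative opening of the oxirane.
  - The strongly delocalised ylide may react sluggishly.
  - E selectivity at C7=C8 may be poor.
  - The polyenyl oxirane may be lost during the thermal equilibration.
- Fallback: it sets out from 7, 12 and 29 and comes back at 33. The last bond moves to the single bond C6–C7, so no new double bond geometry arises.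
  - Commercial (E)-3-iodo-2-methylprop-2-en-1-ol is brominated (CBr4, PPh3) to the allylic bromide F5.
  - F5 with 12 and LiOTf gives the iodoallyl sulfonium salt F6.
  - The ylide epoxidation of step 10 with 7 gives the epoxy vinyl iodide F7.
  - Boron-Wittig reaction of 29 with lithiated bis(pinacolatoboryl)methane (excess, because of the two hydroxyl groups) gives the polyenylboronate F8.
  - Suzuki–Miyaura coupling of F7 and F8 (Pd(PPh3)4, aqueous K3PO4, THF, rt) gives the TES ether F9.
  - TBAF gives 33.
  - The price is exposure of a vinyl oxirane to zerovalent palladium, which is why this is not the first choice.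

**Step 21.**
- What may go wrong: ionisation gives a decaenyl cation. It may be captured at its far end C3' by the side-chain hydroxyl group, may lose a proton with a shift of all double bonds, or may be accompanied by dehydration of a tertiary alcohol.
- Fallback: it sets out from 25 and 27 and comes back at 31. Phosphorus is brought in with the hydroxyl-free central block.
  - TBAF converts 25 into the triol F10, and MnO2 gives the dienal F11.
  - NaBH4 reduces 27 to the diol F12, and PPh3·HBr gives the bis(phosphonium) dibromide F13.
  - Wittig reaction of excess F13 (one equivalent of NaOMe) with F11 forms C7'=C8' and leaves the second phosphonium group in place, which is 31.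

**Step 2.**
- What may go wrong: discrimination between the two alkenes may be insufficient, with hydration of the prenyl group as well. Both react through tertiary radicals and differ only in steric access.
- Fallback: it sets out from 8 and comes back at 4. No alkene has to be told from another.
  - PBr3 converts 8 into prenyl bromide F14.
  - The dianion of commercial ethyl 3-hydroxy-3-methylbutanoate (2 equiv LDA) is alkylated with F14 to the racemic hydroxy ester F15.
  - LiAlH4 gives the racemic diol F16.
  - The lipase/vinyl acetate resolution of step 1 is applied to F16 and is expected to acylate the enantiomer of the same spatial sense, which gives 4.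

## Further compounds

F1 | step 10 | (E)-enone, C3=C4–C5(=O)CH3, TES ether | CC(=O)/C=C/[C@@H](CC=C(C)C)C(C)(C)O[Si](CC)(CC)CC
F2 | step 10 | trans-epoxy methyl ketone, oxirane configured as in 16 | CC(C)=CC[C@H]([C@H]1O[C@@H]1C(C)=O)C(C)(C)O[Si](CC)(CC)CC
F3 | step 10 | ethyl (E)-epoxy enoate, TES ether | CC(C)=CC[C@H]([C@H]1O[C@@H]1/C(C)=C/C(=O)OCC)C(C)(C)O[Si](CC)(CC)CC
F4 | step 10 | epoxy allylic alcohol, TES ether | CC(C)=CC[C@H]([C@H]1O[C@@H]1/C(C)=C/CO)C(C)(C)O[Si](CC)(CC)CC
F5 | step 22 | (E)-3-bromo-1-iodo-2-methylprop-1-ene | BrC/C(C)=C/I
F6 | step 22 | S-[(E)-3-iodo-2-methylallyl]isothiocineolium triflate | C[C@@H]1CC[C@@H]2C[C@H]1[S@@+](C/C(C)=C/I)C2(C)C.[O-]S(=O)(=O)C(F)(F)F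
F7 | step 22 | epoxy vinyl iodide (2R,3R,4R,5E), TES ether | CC(C)=CC[C@H]([C@H]1O[C@@H]1/C(C)=C/I)C(C)(C)O[Si](CC)(CC)CC
F8 | step 22 | all-E C36 polyenyl pinacolboronate (B on C7) | CC1(C)OB(OC1(C)C)/C=C/C(C)=C/C=C/C(C)=C/C=C/C=C(C)/C=C/C=C(C)/C=C/C=C(C)/C=C/[C@H](CCC(C)(C)O)C(C)(C)O
F9 | step 22 | C1-O-triethylsilyl ether of 33 | CC(C)=CC[C@H]([C@H]1O[C@@H]1/C(C)=C/C=C/C(C)=C/C=C/C(C)=C/C=C/C=C(C)/C=C/C=C(C)/C=C/C=C(C)/C=C/[C@H](CCC(C)(C)O)C(C)(C)O)C(C)(C)O[Si](CC)(CC)CC
F10 | step 21 | (2E,4E,6S)-6-(2-hydroxypropan-2-yl)-3,9-dimethyldeca-2,4-diene-1,9-diol | OC/C=C(C)/C=C/[C@H](CCC(C)(C)O)C(C)(C)O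
F11 | step 21 | (2E,4E,6S)-9-hydroxy-6-(2-hydroxypropan-2-yl)-3,9-dimethyldeca-2,4-dienal | O=C/C=C(C)/C=C/[C@H](CCC(C)(C)O)C(C)(C)O
F12 | step 21 | 8,8'-diapocarotene-8,8'-diol | OC/C(C)=C/C=C/C(C)=C/C=C/C=C(C)/C=C/C=C(C)/CO
F13 | step 21 | 8,8'-diapocarotene-8,8'-diylbis(triphenylphosphonium) dibromide | [Br-].[Br-].c1ccccc1[P+](c1ccccc1)(c1ccccc1)C/C(C)=C/C=C/C(C)=C/C=C/C=C(C)/C=C/C=C(C)/C[P+](c1ccccc1)(c1ccccc1)c1ccccc1
F14 | step 2 | prenyl bromide | CC(C)=CCBr
F15 | step 2 | ethyl (±)-2-(2-hydroxypropan-2-yl)-5-methylhex-4-enoate | CCOC(=O)C(CC=C(C)C)C(C)(C)O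
F16 | step 2 | (±)-2-(2-hydroxypropan-2-yl)-5-methylhex-4-en-1-ol | CC(C)=CCC(CO)C(C)(C)O
A1 | alternative 1 | ethyl (2E,4E,6R)-6-(2-hydroxypropan-2-yl)-3,9-dimethyldeca-2,4,8-trienoate | CCOC(=O)/C=C(C)/C=C/[C@@H](CC=C(C)C)C(C)(C)O
A2 | alternative 1 | left C20 epoxy phosphonium bromide (P on C11) | CC(C)=CC[C@H]([C@H]1O[C@@H]1/C(C)=C/C=C/C(C)=C/C[P+](c1ccccc1)(c1ccccc1)c1ccccc1)C(C)(C)O.[Br-]
A3 | alternative 1 | (2E,4E,6E)-2,7-dimethylocta-2,4,6-trienedial | O=C/C(C)=C/C=C/C=C(C)/C=O
A4 | alternative 1 | right C20 phosphonium bromide (P on C11') | c1ccccc1[P+](c1ccccc1)(c1ccccc1)C/C=C(C)/C=C/C=C(C)/C=C/[C@H](CCC(C)(C)O)C(C)(C)O.[Br-]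
A5 | alternative 2 | (2R,2'S)-C50 tridecaene with C3=C4 in place of the oxirane | CC(C)=CC[C@H](/C=C/C(C)=C/C=C/C(C)=C/C=C/C(C)=C/C=C/C=C(C)/C=C/C=C(C)/C=C/C=C(C)/C=C/[C@H](CCC(C)(C)O)C(C)(C)O)C(C)(C)O
A6 | alternative 3 | C40 dodecaenylmethyl isothiocineolium triflate (S on C4) | C[C@@H]1CC[C@@H]2C[C@H]1[S@@+](C/C(C)=C/C=C/C(C)=C/C=C/C(C)=C/C=C/C=C(C)/C=C/C=C(C)/C=C/C=C(C)/C=C/[C@H](CCC(C)(C)O)C(C)(C)O)C2(C)C.[O-]S(=O)(=O)C(F)(F)F
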